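**Plan**

- Retrosynthesis: the 7''-O-methyl bond is cut first. Then C8–C8a and C4a–C5 are cut in each half (four C–C bonds), which removes both rings A as two molecules of a 1,3-dioxygenated four-carbon diene. Then C2–C3 and O1–C6 of each pyranone are cut (hetero-Diels–Alder). The C3–C3'' bond is never cut; it is the central CH2–CH2 bond of hexane-2,5-dione.
- Enabling feature: each ring A is a benzene ring fused at C4a–C8a and oxygenated at C5 and C7, with C8a bound to O1 and C4a to the C4 carbonyl. A 1-methoxy-1,3-disilyloxydiene places exactly these two oxygens when it adds to the polarised C5=C6 enone bond of a 2-aryl-2,3-dihydropyran-4-one (pyranone C5 becomes C4a, C6 becomes C8a).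
- Forward order: bis-enaminone, bis(aminosiloxydiene), both rings C in one double hetero-Diels–Alder operation, sulfinyl activation at C5/C5', both rings A in one double Diels–Alder–aromatisation, then methylation of one of the two homotopic 7-hydroxyls.
- Stereochemistry: all four centres (2R,3R,2''R,3''R; aryl and C3 substituent cis in each ring) arise in the catalytic asymmetric endo hetero-Diels–Alder step. No later step uses a base able to enolise C3 or open ring C.
- The C5 activating group is phenylsulfinyl, because after cycloaddition it is cis to the C8a hydrogen and can leave by thermal syn elimination.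

Key step: step 8

Assumption: the R-configured catalyst Rh2(R-BPTPI)4 is taken to give the 2R,3R series with 4-methoxybenzaldehyde; if its facial sense proves opposite, the S-configured catalyst is used and nothing else changes.

**Route**

Step 1
Reactants: 1 hexane-2,5-dione; 2 N,N-dimethylformamide dimethyl acetal (3 equiv)
Product: 3 (1E,7E)-1,8-bis(dimethylamino)octa-1,7-diene-3,6-dione
Conditions: neat, 100 °C, MeOH distilled off
Reagents that add atoms: none
Why: Enaminone formation by condensation of the amide acetal at the two methyl groups, the less hindered α-positions of a methyl alkyl ketone; the central CH2–CH2 bond that becomes C3–C3'' is left untouched.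

Step 2
Reactants: 3 (1E,7E)-1,8-bis(dimethylamino)octa-1,7-diene-3,6-dione
Product: 4 (1E,3Z,5Z,7E)-3,6-bis(tert-butyldimethylsilyloxy)-N1,N1,N8,N8-tetramethylocta-1,3,5,7-tetraene-1,8-diamine
Conditions: TBSOTf (2.3 equiv), Et3N (3 equiv), Et2O, −78 → 0 °C; used crude
Reagents that add atoms: tert-butyldimethylsilyl trifluoromethanesulfonate, CC(C)(C)[Si](C)(C)OS(=O)(=O)C(F)(F)F
Why: Soft enolisation (O-silylation of each vinylogous amide, then deprotonation of the α'-CH2 by the amine), the usual entry to 1-amino-3-siloxydienes; the Z enol ethers expected on steric grounds put the chain substituent on the outside of each diene, which later fixes the cis C2/C3 relationship.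

Step 3
Reactants: 4 (1E,3Z,5Z,7E)-3,6-bis(tert-butyldimethylsilyloxy)-N1,N1,N8,N8-tetramethylocta-1,3,5,7-tetraene-1,8-diamine; 5 4-methoxybenzaldehyde (2.2 equiv)
Product: 7 (2R,2'R,3R,3'R)-2,2'-bis(4-methoxyphenyl)-2,2',3,3'-tetrahydro-4H,4'H-[3,3'-bipyran]-4,4'-dione, via double cycloadduct 6 (not isolated)
Conditions: Rh2(R-BPTPI)4 (2 mol %; BPTPI = 3-(benzo-fused phthalimido)piperidin-2-onate), CH2Cl2, −40 → 0 °C; then AcCl, −78 °C
Reagents that add atoms: none
Why: Catalytic asymmetric endo hetero-Diels–Alder reaction of a 4-substituted 1-amino-3-siloxydiene with an aryl aldehyde, followed by acyl chloride-induced loss of the amine and the silyl group: the chiral Lewis acid selects the aldehyde face (C2 and C2' both R), endo addition to the Z enol ether places aryl and C3 substituent cis (C3 and C3' both R), and catalyst control in both events should favour the C2-symmetric isomer over the meso isomer, which is removed by chromatography.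

Step 4
Reactants: 7 (2R,2'R,3R,3'R)-2,2'-bis(4-methoxyphenyl)-2,2',3,3'-tetrahydro-4H,4'H-[3,3'-bipyran]-4,4'-dione
Product: 9 (2R,2'R,3R,3'R)-2,2'-bis(4-methoxyphenyl)-5,5'-bis(phenylsulfanyl)-2,2',3,3'-tetrahydro-4H,4'H-[3,3'-bipyran]-4,4'-dione, via bis-chlorosulfide adduct 8 (not isolated)
Conditions: PhSCl (distilled, 2.2 equiv), CH2Cl2, −78 °C; then Et3N, −78 → 0 °C
Reagents that add atoms: benzenesulfenyl chloride, ClSc1ccccc1
Why: Electrophilic α-sulfenylation of a β-alkoxy enone by addition of the sulfenyl chloride across the enol ether bond (sulfur to the nucleophilic C5, chloride to C6) and amine-induced loss of HCl; C2 and C3 are remote from the reacting bond and Et3N at low temperature should not enolise the vinylogous ester.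

Step 5
Reactants: 9 (2R,2'R,3R,3'R)-2,2'-bis(4-methoxyphenyl)-5,5'-bis(phenylsulfanyl)-2,2',3,3'-tetrahydro-4H,4'H-[3,3'-bipyran]-4,4'-dione
Product: 10 (2R,2'R,3R,3'R)-2,2'-bis(4-methoxyphenyl)-5,5'-bis(phenylsulfinyl)-2,2',3,3'-tetrahydro-4H,4'H-[3,3'-bipyran]-4,4'-dione (mixture of sulfur epimers)
Conditions: mCPBA (2.0 equiv), CH2Cl2, −78 °C
Reagents that add atoms: 3-chloroperoxybenzoic acid, OOC(=O)c1cccc(Cl)c1
Why: Chemoselective sulfide-to-sulfoxide oxidation with one equivalent of peracid per sulfur at low temperature; the electron-poor enone bond and the anisyl rings should not react, and the configuration at sulfur is irrelevant because sulfur is lost in step 8.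

Step 6
Reactants: 11 methyl acetoacetate
Product: 12 methyl 3-(trimethylsilyloxy)but-2-enoate (E/Z mixture)
Conditions: TMSCl, Et3N, hexane, 20 °C
Reagents that add atoms: chlorotrimethylsilane, C[Si](C)(C)Cl
Why: Silyl enol ether formation by O-silylation of the enol of a β-keto ester under amine base.

Step 7
Reactants: 12 methyl 3-(trimethylsilyloxy)but-2-enoate
Product: 14 1-methoxy-1,3-bis(trimethylsilyloxy)buta-1,3-diene, via lithium dienolate 13 (not isolated)
Conditions: LiN(i-Pr)2, THF, −78 °C; then TMSCl, −78 → 0 °C; distilled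
Reagents that add atoms: chlorotrimethylsilane, C[Si](C)(C)Cl
Why: γ-Deprotonation of the silyloxy crotonate and O-silylation of the dienolate, the standard preparation of 1,3-bis(silyloxy)dienes (silyl ketene acetal formation).

Step 8
Reactants: 10 (2R,2'R,3R,3'R)-2,2'-bis(4-methoxyphenyl)-5,5'-bis(phenylsulfinyl)-2,2',3,3'-tetrahydro-4H,4'H-[3,3'-bipyran]-4,4'-dione; 14 1-methoxy-1,3-bis(trimethylsilyloxy)buta-1,3-diene (3 equiv per enone)
Product: 17 (2R,2''R,3R,3''R)-5,5'',7,7''-tetrahydroxy-4',4'''-dimethoxy-3,3''-biflavanone, via double Diels–Alder adduct 15 (not isolated), via bis-silyl ether 16 (not isolated)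
Conditions: toluene, no Lewis acid, 0 → 50 °C; then aq. citric acid, THF, 0 °C
Reagents that add atoms: none
Why: Proposed new method: the electron-rich diene should add across each sulfinyl-activated C5=C6 bond in a polarised, asynchronous [4+2] sense, its CH2 terminus bonding to C6 (the future C8a, the electrophilic β-carbon of the vinylogous ester) and its ketene acetal carbon to the sulfinyl-bearing C5 (the future C4a), so that each ring A is closed by intermolecular cycloaddition forming C8–C8a and C4a–C5 (a Mukaiyama–Michael addition followed by ring closure on the same atoms would give the same adduct). In adduct 15 the sulfinyl group at C4a and the hydrogen at C8a are cis, the geometry needed for thermal syn elimination of benzenesulfenic acid, which should give the C4a=C8a bond without base; loss of methoxytrimethylsilane from the C5 ketal and enolisation then aromatise each ring to 16, and mild acid frees the 7-hydroxyls. The closest known reaction type is the Diels–Alder addition–aromatisation of 1,3-dioxygenated silyloxydienes with sulfinylquinones, with halo-quinones and with chromones carrying a sulfinyl or acyl group at C3; an α-sulfinyl 2,3-dihydropyran-4-one has not been used as the dienophile. No stereocentre is created, because the sp3 centres of 15 are lost on aromatisation, and the C2 and C3 centres are never exposed to base. The step needs regioselectivity, secured by the polarity match of the diene terminus with C6 that ketone and sulfoxide both reinforce, and elimination towards C4a=C8a in preference to cleavage of the O1–C8a bond, secured by a leaving group that departs through a cyclic syn transition state (a bromide at C4a would be cis to a non-acidic C8a–H and could leave only by base-induced pathways that open the pyranone).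

Step 9
Reactants: 17 (2R,2''R,3R,3''R)-5,5'',7,7''-tetrahydroxy-4',4'''-dimethoxy-3,3''-biflavanone
Product: 18 (2R,2''R,3R,3''R)-5,5'',7-trihydroxy-7'',4',4'''-trimethoxy-3,3''-biflavanone (target)
Conditions: TMSCHN2 (1.0 equiv), MeOH–toluene, 0 → 20 °C; recovered 17 recycled
Reagents that add atoms: (trimethylsilyl)diazomethane, C[Si](C)(C)C=[N+]=[N-]
Why: Diazoalkane O-methylation of the most acidic phenol: the unchelated 7-hydroxyls should react much faster than the hydrogen-bonded 5-hydroxyls, the two 7-hydroxyls are homotopic so either gives the same product, and one equivalent of reagent without added base should limit dimethylation and avoid the base-induced cis-to-trans isomerisation at C3.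

**Compound list**

1 | hexane-2,5-dione | CC(=O)CCC(C)=O | starting material
2 | N,N-dimethylformamide dimethyl acetal | COC(OC)N(C)C | starting material
3 | (1E,7E)-1,8-bis(dimethylamino)octa-1,7-diene-3,6-dione | CN(C)/C=C/C(=O)CCC(=O)/C=C/N(C)C | intermediate
4 | (1E,3Z,5Z,7E)-3,6-bis(tert-butyldimethylsilyloxy)-N1,N1,N8,N8-tetramethylocta-1,3,5,7-tetraene-1,8-diamine | CN(C)/C=C/C(O[Si](C)(C)C(C)(C)C)=C/C=C(O[Si](C)(C)C(C)(C)C)/C=C/N(C)C | intermediate
5 | 4-methoxybenzaldehyde | COc1ccc(C=O)cc1 | starting material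
6 | (2R,2'R,3R,3'R,6S,6'S)-4,4'-bis(tert-butyldimethylsilyloxy)-6,6'-bis(dimethylamino)-2,2'-bis(4-methoxyphenyl)-3,3',6,6'-tetrahydro-2H,2'H-3,3'-bipyran (all-cis double cycloadduct) | COc1ccc([C@@H]2O[C@H](N(C)C)C=C(O[Si](C)(C)C(C)(C)C)[C@@H]2[C@H]2C(O[Si](C)(C)C(C)(C)C)=C[C@@H](N(C)C)O[C@H]2c2ccc(OC)cc2)cc1 | intermediate
7 | (2R,2'R,3R,3'R)-2,2'-bis(4-methoxyphenyl)-2,2',3,3'-tetrahydro-4H,4'H-[3,3'-bipyran]-4,4'-dione | COc1ccc([C@@H]2OC=CC(=O)[C@@H]2[C@H]2C(=O)C=CO[C@H]2c2ccc(OC)cc2)cc1 | intermediate
8 | (2R,2'R,3R,3'R)-6,6'-dichloro-2,2'-bis(4-methoxyphenyl)-5,5'-bis(phenylsulfanyl)-3,3'-bi(tetrahydropyran)-4,4'-dione (C5/C6 configuration not defined) | COc1ccc([C@@H]2OC(Cl)C(Sc3ccccc3)C(=O)[C@@H]2[C@H]2C(=O)C(Sc3ccccc3)C(Cl)O[C@H]2c2ccc(OC)cc2)cc1 | intermediate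
9 | (2R,2'R,3R,3'R)-2,2'-bis(4-methoxyphenyl)-5,5'-bis(phenylsulfanyl)-2,2',3,3'-tetrahydro-4H,4'H-[3,3'-bipyran]-4,4'-dione | COc1ccc([C@@H]2OC=C(Sc3ccccc3)C(=O)[C@@H]2[C@H]2C(=O)C(Sc3ccccc3)=CO[C@H]2c2ccc(OC)cc2)cc1 | intermediate
10 | (2R,2'R,3R,3'R)-2,2'-bis(4-methoxyphenyl)-5,5'-bis(phenylsulfinyl)-2,2',3,3'-tetrahydro-4H,4'H-[3,3'-bipyran]-4,4'-dione (sulfur configuration not defined) | COc1ccc([C@@H]2OC=C(S(=O)c3ccccc3)C(=O)[C@@H]2[C@H]2C(=O)C(S(=O)c3ccccc3)=CO[C@H]2c2ccc(OC)cc2)cc1 | intermediate
11 | methyl acetoacetate | COC(=O)CC(C)=O | starting material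
12 | methyl 3-(trimethylsilyloxy)but-2-enoate | COC(=O)C=C(C)O[Si](C)(C)C | intermediate
13 | lithium 1-methoxy-3-(trimethylsilyloxy)buta-1,3-dien-1-olate | [Li+].[O-]C(OC)=CC(=C)O[Si](C)(C)C | intermediate
14 | 1-methoxy-1,3-bis(trimethylsilyloxy)buta-1,3-diene | C=C(O[Si](C)(C)C)C=C(OC)O[Si](C)(C)C | intermediate
15 | double [4+2] adduct: (2R,2'R,3R,3'R)-5,5'-dimethoxy-2,2'-bis(4-methoxyphenyl)-4a,4a'-bis(phenylsulfinyl)-5,5',7,7'-tetrakis(trimethylsilyloxy)-2,2',3,3',4a,4a',5,5',8,8',8a,8a'-dodecahydro-[3,3'-bichromene]-4,4'-dione (new sp3 centres and sulfur not defined) | COc1ccc([C@@H]2OC3CC(O[Si](C)(C)C)=CC(OC)(O[Si](C)(C)C)C3(S(=O)c3ccccc3)C(=O)[C@@H]2[C@H]2C(=O)C3(S(=O)c4ccccc4)C(OC)(O[Si](C)(C)C)C=C(O[Si](C)(C)C)CC3O[C@H]2c2ccc(OC)cc2)cc1 | intermediate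
16 | (2R,2''R,3R,3''R)-5,5''-dihydroxy-4',4'''-dimethoxy-7,7''-bis(trimethylsilyloxy)-3,3''-biflavanone | COc1ccc([C@@H]2Oc3cc(O[Si](C)(C)C)cc(O)c3C(=O)[C@@H]2[C@H]2C(=O)c3c(O)cc(O[Si](C)(C)C)cc3O[C@H]2c2ccc(OC)cc2)cc1 | intermediate
17 | (2R,2''R,3R,3''R)-5,5'',7,7''-tetrahydroxy-4',4'''-dimethoxy-3,3''-biflavanone | COc1ccc([C@@H]2Oc3cc(O)cc(O)c3C(=O)[C@@H]2[C@H]2C(=O)c3c(O)cc(O)cc3O[C@H]2c2ccc(OC)cc2)cc1 | intermediate
18 | (2R,2''R,3R,3''R)-5,5'',7-trihydroxy-7'',4',4'''-trimethoxy-3,3''-biflavanone | COc1ccc([C@@H]2Oc3cc(O)cc(O)c3C(=O)[C@@H]2[C@H]2C(=O)c3c(O)cc(OC)cc3O[C@H]2c2ccc(OC)cc2)cc1 | target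

**Step count**

Total: 9 steps. Longest linear sequence: 7 steps (steps 1–5, 8 and 9); the diene branch (steps 6 and 7) joins at step 8.

**Steps most likely to fail**

1. Step 8 (carries the label). The diene may add only in conjugate fashion, or be consumed in a Pummerer-type reaction with the sulfoxide, or the adduct may open at the O1–C8a bond instead of losing sulfenic acid. The fallback uses known chemistry, sets out from 5 and returns at 17; rings A are taken from a phloroglucinol building block and the C3–C3'' bond is made between two flavones.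
   - Claisen–Schmidt condensation of 5 with 1-[2,4-bis(benzyloxy)-6-hydroxyphenyl]ethan-1-one F1 (KOH, EtOH) gives the (E)-chalcone F2.
   - Oxidative cyclisation (catalytic I2, DMSO, 120 °C) gives 5,7-bis(benzyloxy)-4'-methoxyflavone F3.
   - Lithiation at C3 and iodination (LiN(i-Pr)2, THF, −78 °C; I2) gives the 3-iodoflavone F4.
   - Ullmann homocoupling (Cu powder, DMF, 130 °C) gives the 3,3''-biflavone F5.
   - Hydrogenation over Pd on carbon (H2, EtOAc–MeOH) adds syn to each C2=C3 bond, which makes both rings cis, and cleaves the four benzyl ethers.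
   - The C2-symmetric all-cis tetraol is separated from the meso isomer and resolved on a chiral stationary phase to give 17.

2. Step 3. The second cycloaddition on the hindered diene may be slow, some exo addition may give a trans ring, or the second event may take the opposite facial sense and give the meso isomer. The fallback sets out from 5 and returns at 7; rings C are closed by aldol addition and cyclisation instead of cycloaddition.
   - (1E,7E)-1,8-Dichloroocta-1,7-diene-3,6-dione F6 is prepared from succinyl chloride and acetylene (AlCl3, CH2Cl2).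
   - F6 is converted into its bis(Z)-boron enolate with the enantiomer of diisopinocampheylboron triflate that gives R carbinols (i-Pr2NEt, CH2Cl2, −78 °C) and added to 5 (2 equiv), giving the bis-syn-aldol F7.
   - TMSOTf and i-Pr2NEt close both rings by oxa-Michael addition and loss of chloride, with retention at all four centres (syn aldol becomes the cis pyranone), giving 7.

3. Step 4. The sulfenyl chloride may attack the anisyl rings, the p-methoxybenzylic C2–O bond may ionise in the chloro adduct, or the elimination may be incomplete. The fallback sets out from 7 and returns at 9; sulfur is introduced by cross-coupling instead of electrophilic addition.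
   - α-Iodination (I2, pyridine, CH2Cl2, 20 °C) gives the 5,5'-diiodide F8.
   - C–S coupling with thiophenol (Pd2(dba)3, Xantphos, i-Pr2NEt, dioxane, 80 °C) gives 9.

**Further compounds**

F1 | step 8 | 1-[2,4-bis(benzyloxy)-6-hydroxyphenyl]ethan-1-one | CC(=O)c1c(O)cc(OCc2ccccc2)cc1OCc1ccccc1
F2 | step 8 | (E)-1-[2,4-bis(benzyloxy)-6-hydroxyphenyl]-3-(4-methoxyphenyl)prop-2-en-1-one | COc1ccc(/C=C/C(=O)c2c(O)cc(OCc3ccccc3)cc2OCc2ccccc2)cc1
F3 | step 8 | 5,7-bis(benzyloxy)-2-(4-methoxyphenyl)-4H-chromen-4-one | COc1ccc(-c2cc(=O)c3c(OCc4ccccc4)cc(OCc4ccccc4)cc3o2)cc1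
F4 | step 8 | 5,7-bis(benzyloxy)-3-iodo-2-(4-methoxyphenyl)-4H-chromen-4-one | COc1ccc(-c2oc3cc(OCc4ccccc4)cc(OCc4ccccc4)c3c(=O)c2I)cc1
F5 | step 8 | 5,5'',7,7''-tetrakis(benzyloxy)-4',4'''-dimethoxy-3,3''-biflavone | COc1ccc(-c2oc3cc(OCc4ccccc4)cc(OCc4ccccc4)c3c(=O)c2-c2c(-c3ccc(OC)cc3)oc3cc(OCc4ccccc4)cc(OCc4ccccc4)c3c2=O)cc1
F6 | step 3 | (1E,7E)-1,8-dichloroocta-1,7-diene-3,6-dione | Cl/C=C/C(=O)CCC(=O)/C=C/Cl
F7 | step 3 | (1E,4R,5R,7E)-1,8-dichloro-4,5-bis[(R)-hydroxy(4-methoxyphenyl)methyl]octa-1,7-diene-3,6-dione | COc1ccc([C@H](O)[C@H](C(=O)/C=C/Cl)[C@@H](C(=O)/C=C/Cl)[C@@H](O)c2ccc(OC)cc2)cc1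
F8 | step 4 | (2R,2'R,3R,3'R)-5,5'-diiodo-2,2'-bis(4-methoxyphenyl)-2,2',3,3'-tetrahydro-4H,4'H-[3,3'-bipyran]-4,4'-dione | COc1ccc([C@@H]2OC=C(I)C(=O)[C@@H]2[C@H]2C(=O)C(I)=CO[C@H]2c2ccc(OC)cc2)cc1
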